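The earlier runs and the new flask come from a simulation from invented constants; noise was put on by code.

Monday's flask, charged with 1.50 times Saturday's D at equal J and Q, read 1.93 times Saturday's E at 6.00 h (taken between its readings) but 1.59 times at 15.0 h, so its lead shrank. Saturday's flask is the one asked about, followed on to 4.0 d.

| flask | J | Q | D | remark | time |
|---|---|---|---|---|---|
| Saturday's | 0.40 M | 0.52 M | 0.60 M | the very flask that is asked about, followed so far |  |
| Monday's | 0.40 M | 0.52 M | 0.90 M | run made earlier |  |
| flask | 0.40 M | 0.520 M | 0.600 M |  | 4.0 d |

| run | time / h | E / % |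
|---|---|---|
| Saturday's | 2.00 | 1.5 |
| Saturday's | 6.00 | 4.6 |
| Saturday's | 10.0 | 13.7 |
| Saturday's | 15.0 | 19.8 |
| Saturday's | 20.0 | 27.6 |
| Saturday's | 30.0 | 38.7 |
| Monday's | 3.00 | 1.7 |
| Monday's | 5.00 | 7.1 |
| Monday's | 8.00 | 12.5 |
| Monday's | 15.0 | 31.4 |
| Monday's | 25.0 | 46.8 |
| Monday's | 40.0 | 62.0 |

(standard deviation of a reading: 1 percentage point)

* amount of E in percent of the J charged, at 5.0 h, 25 h and 4.0 d

The early ratio is a rough reading, since the scatter is large on so few percent, but it leans towards the square of the charge ratio, 2.25, and the later one towards the ratio itself. With the slow start of both runs, this reckoning takes it that E is joined from two partners, each made slowly and each costing one D, the joining counted as instantaneous. Two D then buy one E, and that gives the D ceiling, the charge of D over two charges of J, as a fraction of the J charged: 75.0% in Saturday's flask. In Monday's flask it is 112%, above the J charged, so there J would be the limiting reagent, and in Saturday's flask D.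

Let the rate of E be a pace times the fraction of J left times the distance to the ceiling. Integrated to each run's last reading, this gives a pace of 0.0315 h⁻¹ from Saturday's flask and 0.0333 h⁻¹ from Monday's. Carried to 4.0 d in Saturday's flask, the two paces give 61.4% and 62.3%. That agreement tests the pace; the price of two D rests on the early lead.

At 25 h the law gives 34.9% and Saturday's neighbouring readings 33.1%. At 5.0 h they part: the law gives 10.4%, the readings 3.82%. The law is the one that cheats, since it books J lost as E at once, and partners not yet joined are not E. The reckoning therefore keeps the readings for the two early times and the law for 4.0 d.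

The forecast gives 5%, 33.5% and 68%, with the remark “The long extrapolation is the weak point.”

The flask gives 2.97%, 32.5% and 61.0%.

    J + D → X (k = 1.40 × 10⁻⁵ L mol⁻¹ s⁻¹)
    D + Q → Z (k = 1.20 × 10⁻⁵ L mol⁻¹ s⁻¹)
    X + Z → E (k = 8.40 × 10⁻⁴ L mol⁻¹ s⁻¹)

Up to 0.400 d, J with D made X and D with Q made Z, D going to the second step at 1.1 times the rate of the first at the start, and X stood at 10.8% of the J charged beside E at 10.6%. X and Z joined alongside those two steps, with 80% of that step's turnover up to 4.0 d done by 2.00 d, X having a half-life of 0.18 d at 0.722 d against 1.8 d for J, while D fell to 10.0% of its charge at 4.00 d and 0% at 40.0 d, where E stood at 68.4%, under the ceiling of 75.0%, with Z at 0.0527 M.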